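What share of G in G plus J stands in this flask at 0.15 s, and what at 3.0 min?

| setting | eta | gamma | zeta | flask |
|---|---|---|---|---|
| X | 0.50 M | 0.50 M | 1 M | 0.50 M |
| Z | 0.37 M | 0.83 M | 0.55 M | 0.550 M |
| D | 25 mM | 25 mM | 25 mM | 25 mM |
| remark | run made earlier | run made earlier | run made earlier |  |
| time |  |  |  | 3.0 min |

| run | time / min | G / % | J / % |
|---|---|---|---|
| eta | 0.250 | 33.9 | 22.0 |
| eta | 0.667 | 34.4 | 22.8 |
| eta | 1.50 | 34.0 | 21.7 |
| eta | 4.00 | 32.4 | 23.1 |
| gamma | 0.250 | 52.7 | 33.7 |
| gamma | 0.667 | 52.3 | 35.1 |
| gamma | 1.50 | 50.7 | 33.7 |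
| gamma | 4.00 | 53.5 | 32.8 |
| zeta | 0.417 | 30.8 | 18.3 |
| zeta | 1.33 | 28.3 | 19.8 |
| zeta | 2.50 | 28.3 | 21.3 |
| zeta | 4.00 | 29.2 | 20.2 |

(readings scatter by 1 percentage point)

* share of G in G plus J at 0.15 s
* share of G in G plus J at 3.0 min



I ask first what the end state must be. In the gamma run at 4.00 min, G plus J make 86.3% of the X charged. If each product took one X and one Z, about 0.0685 M of X and 0.398 M of Z stand beside them while the readings stay flat. I read that as a balance rather than a reagent running out.

The quantity I carry is [G]/[J] pooled over the readings of eta, gamma and zeta, the plateau ratio: 1.51. Read run by run, it is 1.46 in zeta and 1.55 in gamma, though the charges differ. If G and J each stand in balance with X and Z, their ratio does not move with the charges, and these readings fit that, so I take it as thermodynamic control; a steady ratio by itself does not tell this from parallel routes.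

Now the flask in slow motion. At 0.15 s, far earlier than the first reading at 0.250 min, the reaction in this flask has just begun. The share then belongs to the forward rates, which no reading shows, so I hold a wide band there. By 0.250 min the eta run already stands on its plateau, so I expect the middle of this flask to be short. At 3.0 min, 12.0 times that time, my reckoning for this flask gives 60.2%.

The forecast says 60% at 0.15 s and 60% at 3.0 min, on this ground: “This suggests parallel routes of equal order”. My end figure comes from a balance instead.

The flask gives 63.3% at 0.15 s and 60.4% at 3.0 min.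

    X + Z ⇌ G (K = 8.70 L mol⁻¹, k = 0.412 L mol⁻¹ s⁻¹)
    G + D ⇌ J + D, rate k2*[D]*[G] forward; the back reaction follows from the equilibrium constant (k = 1.94 L mol⁻¹ s⁻¹)
    2 D ⇌ Q (K = 63.0 L mol⁻¹, k = 15.3 L mol⁻¹ s⁻¹)
    X + Z ⇌ J (K = 5.70 L mol⁻¹, k = 0.239 L mol⁻¹ s⁻¹)

In this flask, G goes back through X and Z with a half-life of 0.24 min, short against 3.0 min. The neighbour charged with 0.14 M of Z holds 14.3% of G at 3.00 min. Dividing by the plateau ratio gives 9.47% of J, and that neighbour holds 9.38%.

The data are calculated for substances that don't exist, noise included.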